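## Structural features

The target is a cembrane-type 14-membered carbocycle (C1–C14) bridged by a δ-lactone: the lactone oxygen sits on C3, C16 is the carbonyl and C15 (bearing a methyl group) joins C16 to C1, so C1, C2 and C3 belong to both rings. The seven stereocentres form three clusters. The first is C15–C1–C3–C4 on and beside the lactone: the ring bonds at C1 and C3 are cis, the C15 methyl is trans to the C1–C14 bond, and C3–O is anti to the tertiary C4–OH. The second is the trans trisubstituted C11–C12 epoxide (11S,12S), and the third is the isolated C7 carbon that carries the hydroperoxide next to the C8 exocyclic methylene. The fragile groups are the secondary allylic hydroperoxide (base, phosphines, reductants and transition metals destroy it), the epoxide (Brønsted and Lewis acids, transannular attack by the C4 hydroxyl) and the epimerisable C15 centre. The real difficulty is closing the 14-membered ring without putting a stereocentre at risk and then relaying configuration between clusters four to seven bonds apart; C7 has no stereogenic neighbour at all. The key step exploits the fact that C1 is both a ring member and the lactone β-carbon: as the enol triflate carbon of a 3-methyl-5,6-dihydropyran-2-one it is flat and reactive toward zerovalent palladium, so C14 can be joined to it as an alkylzinc. C3 and the new ring then set C1 and C15 in a conjugate reduction.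

## Logic of the disconnections

26 to 25. The C7–O bond is cut; the allylic hydrogen returns to the C8 methyl group and the double bond to C7=C8. The hydroperoxide is the least robust group, so it is made last, by an ene reaction that needs no protecting group. The gain is the loss of the C7 stereocentre and of the only peroxide. The forward step must take hydrogen from the methyl group, not from C6 or C9, and must attack the alkene face that gives 7S.

25 to 24 to 22. The O–Si bond at C4 and then the C1–H and C15–H bonds are cut. Both carbons come from one conjugated alkene, so two stereocentres are traded for an sp2 pair. The forward step must deliver hydride to C1 on the face away from the C3–C4 bond, end with C15 trans, and reduce a tetrasubstituted conjugated alkene beside an isolated alkene and an epoxide.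

22 to 20. The C14–C1 bond is cut. C1 is the only ring carbon that is sp2 and activated, so closure there creates and endangers no stereocentre, and the open chain 20 can be built with acyclic stereocontrol. The forward step needs a C14 organometallic mild enough for epoxide, lactone and triflate, and ring closure must outrun oligomerisation. For that reason iodide and triflate are both introduced after all carbanion chemistry, the triflate last.

20 to 18 to 16 and 17. The triflate S–O bond, the lactone C16–O bond and the C2–C3 bond are cut. This returns the four-carbon lactone unit to a commercial β-keto ester and leaves a non-enolisable aldehyde. The forward aldol must add to the aldehyde face that gives 3R beside the quaternary 4S centre (non-chelation control) and must tolerate the primary iodide.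

16 to 15 to 14 to 13 to 11 to 10 to 9. The oxidation level at C3 and the leaving group at C14 are adjusted, then the C13–C14 bond is cut as a C13=C14 alkene. The epoxide needs an allylic hydroxyl on C13 for reagent control, so C14 must be added afterwards. The homologation must not open the epoxide; the quaternary C12 rules out epimerisation.

9 to 8. The two C–O bonds of the oxirane are cut. Two stereocentres return to an E-allylic alcohol. The forward step must choose C11=C12 over C7=C8, which the directing hydroxyl secures.

8 to 7 to 6. A C6–S bond is restored and the C13–O bond is cut. The sulfone activates C6 for the C5–C6 bond, and the allylic oxidation is done while the sulfone still deactivates C7=C8. The forward desulfonylation must not move the alkene and must come before any epoxide exists.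

6 to 2 and 4. The C5–C6 bond and the O–Si bond at C4 are cut. This separates an achiral C6–C13 terpene unit from a three-carbon unit that brings C4 from the chiral pool. The forward step must open the epoxide only at its CH2 terminus.

2 to 1 and 4 to 3. A C–S bond and a benzylic O–C bond are cut, giving commercial materials. The forward steps are simple substitutions that leave the E-alkene and the C4 centre untouched.

## Other disconnections considered

Alternative 1: The cut is the four C–O bonds of the C3–C4 and C11–C12 oxiranes, traced to the two E-allylic alcohol ends of the triene diol 12-hydroxyfarnesol A1, which holds C2–C13. The forward key step is a double Sharpless epoxidation (Ti(OiPr)4, L-(+)-diethyl tartrate, tert-butyl hydroperoxide) to the bis-epoxy diol A2, with C7=C8 spared for lack of a directing hydroxyl.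
- In its favour: four stereocentres come from one catalytic, reagent-controlled operation on a chain that already has all three methyl groups and the E-C7=C8 alkene. The double reaction should also raise the enantiomeric purity of A2. On stereocentre economy and on reagent control at C3/C4 it is better than the chosen plan, whose C3 rests on substrate control.
- Against it: the two ends of A2 are nearly identical 2,3-epoxy-3-methyl alcohols, yet one must be homologated with the epoxide kept and the other opened. A2 is 3S where the target is 3R, so C3 needs an inversion, and C2 must change from carbinol to a methylene bonded to C1. Differentiating the ends is likely to cost the steps that the double epoxidation saves.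
- Comparison: on structure it covers the same four centres as steps 2, 6 and 13 here. On mechanism it is equal at C11/C12 and better at C3/C4. On step economy it is roughly equal once differentiation and inversion are counted. It offers no ring closure and nothing for C1, C15 or C7, so it complements the chosen closure more than it competes with it.

Alternative 2: The cut is C15–C16 and C16–O at C3. In the forward key step zerovalent palladium adds to the C15 alkenyl triflate of the macrocyclic diol A3, CO inserts, and the C3 hydroxyl captures the acylpalladium to give the α-methylene δ-lactone A4.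
- In its favour: the lactone forms under neutral conditions on an intact carbocycle, and the tertiary C4 hydroxyl can stay free. The 1,1-disubstituted conjugated alkene of A4 should be far easier to reduce than the tetrasubstituted alkene of 22. On both points it is better than the chosen plan.
- Against it: C1 must already be a stereocentre, cis to the C3 hydroxyl, before the step, and it sits α to a ketone in any precursor of A3. The carbocycle must be closed by another, unspecified C–C bond formation, so the hardest problem is only moved. A hindered secondary alcohol next to the quaternary C4 may capture the acylpalladium slowly.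
- Comparison: on structure it closes the small ring, whereas the chosen step closes the large ring and postpones C1. On mechanism the two are equal, since both start with oxidative addition of zerovalent palladium to an enol-type triflate. C15 is set by protonation in both (equal). On step economy it is likely to be longer, because a separate macrocyclisation and separate control of C1 are needed.

Alternative 3: The cut is the C9–C10 bond, reached by ring contraction. In the forward key step zerovalent palladium ionises the allylic ester of the 16-membered β-keto ester A5, CO2 is lost, and the C9 enolate recombines with the C10 allyl terminus to give the 14-membered ketone A6 with the E-C11=C12 alkene.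
- In its favour: the ring is first closed by macrolactonisation, a dependable closure, and the C–C bond then forms inside an ion pair at ordinary concentration. This is better than a high-dilution organometallic macrocyclisation. The enolate is generated regiospecifically without base. The C7 oxygen is set before the ring exists, by acyclic chemistry, which is better than a late ene reaction for control at C7.
- Against it: A6 still lacks the epoxide, the exocyclic methylene and the peroxide. The C11=C12 alkene would have to be epoxidised face-selectively on a macrocycle without a directing group, and the hindered C8 ketone methylenated beside the C7 silyl ether. A6 carries the C7 oxygen in the configuration opposite to that of the target, so the hydroperoxide would have to enter by displacement with inversion at an allylic carbon, with the C4 hydroxyl able to compete by tetrahydrofuran formation. C7 is α to the ketone and could epimerise if the enolate equilibrates.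
- Comparison: on structure it keeps the lactone stereocentres through the closure, as the chosen plan does (equal). On mechanism it is ionic and tolerant, and better in closure reliability. On step economy it is worse, with at least five operations after ring formation against three here.

Key step: step 15

Remark: position labels C1–C16 are those defined under Structural features; species formed by simple deprotonation and members of catalytic cycles are treated as transient and carry no number, whereas intermediates that accumulate in the flask are numbered.

## Steps

Step 1
Reactants: 1 geranyl bromide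
Product: 2 geranyl phenyl sulfone
Conditions: PhSO2Na, DMF, rt
Reagents that add atoms: sodium benzenesulfinate, [Na+].[O-]S(=O)c1ccccc1
Why: SN2 displacement of the allylic bromide by the soft sulfur end of the sulfinate; the E-C7=C8 geometry is untouched and the sulfone acidifies C6 for the later C5–C6 bond.

Step 2
Reactants: 3 (R)-2-methylglycidol
Product: 4 (2S)-2-[(4-methoxybenzyloxy)methyl]-2-methyloxirane
Conditions: NaH, 4-methoxybenzyl chloride, n-Bu4NI (cat.), THF/DMF, 0 °C to rt
Reagents that add atoms: 4-methoxybenzyl chloride, COc1ccc(CCl)cc1
Why: Williamson etherification of the primary alkoxide; a Payne rearrangement of this alkoxide is degenerate and returns the same enantiomer. The descriptor changes from R to S only because the ether arm now outranks the ring CH2; the spatial arrangement is unchanged.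

Step 3
Reactants: 2 geranyl phenyl sulfone; 4 (2S)-2-[(4-methoxybenzyloxy)methyl]-2-methyloxirane
Product: 6 C3–C13 sulfone with C4 triethylsilyl ether and C3 4-methoxybenzyl ether (both C6 epimers), via lithium alkoxide 5 (not isolated)
Conditions: n-BuLi, THF/DMPU, −78 °C; 4, −78 to 0 °C; Et3SiCl, 0 °C to rt
Reagents that add atoms: chlorotriethylsilane, CC[Si](Cl)(CC)CC
Why: The α-sulfonyl allyl anion opens the 2,2-disubstituted epoxide at its CH2 terminus (SN2, C5–C6 bond), so the C4 centre of 3 is carried over as 4S without touching a bond to it. The tertiary lithium alkoxide 5 is silylated in the same flask, which saves a separate protection. The C6 centre is a mixture and is erased in step 5.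

Step 4
Reactants: 6 C3–C13 sulfone
Product: 7 C13 allylic alcohol (11E) of the sulfone
Conditions: SeO2 (cat.), t-BuOOH, salicylic acid (cat.), CH2Cl2, 0 °C to rt, partial conversion
Reagents that add atoms: selenium dioxide, O=[Se]=O; tert-butyl hydroperoxide, CC(C)(C)OO
Why: Allylic oxidation by SeO2 (ene reaction, then [2,3]-sigmatropic shift) attacks the electron-rich terminal isopropylidene at its E-methyl group, giving the E-allylic alcohol. The C7=C8 alkene is deactivated by the allylic sulfone.

Step 5
Reactants: 7 C13 allylic alcohol of the sulfone
Product: 8 (2E,6E,10S)-11-(4-methoxybenzyloxy)-2,6,10-trimethyl-10-(triethylsilyloxy)undeca-2,6-dien-1-ol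
Conditions: PdCl2(dppp) (cat., dppp = Ph2P(CH2)3PPh2), LiBHEt3, THF, 0 °C
Reagents that add atoms: none
Why: Palladium-catalysed reductive desulfonylation: zerovalent palladium ionises the allylic C–S bond and hydride is delivered to the less substituted allyl terminus C6, so the E-C7=C8 alkene should stay in place. The step is run before any epoxide exists because LiBHEt3 would open one.

Step 6
Reactants: 8 dienol
Product: 9 (11S,12S)-epoxy alcohol
Conditions: Ti(OiPr)4 (cat.), L-(+)-diethyl tartrate, t-BuOOH, 4 Å molecular sieves, CH2Cl2, −20 °C
Reagents that add atoms: tert-butyl hydroperoxide, CC(C)(C)OO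
Why: Sharpless asymmetric epoxidation: the C13 hydroxyl binds tetravalent titanium and the L-(+)-tartrate ligand directs oxygen to the face that gives the (S,S) oxirane of an E-allylic alcohol. C7=C8 has no directing hydroxyl and should stay.

Step 7
Reactants: 9 epoxy alcohol
Product: 10 epoxy aldehyde (C13 aldehyde)
Conditions: Dess–Martin periodinane, NaHCO3, CH2Cl2, 0 °C to rt
Reagents that add atoms: none
Why: Buffered Dess–Martin oxidation; the α-carbon C12 is quaternary, so the epoxy aldehyde can neither enolise nor epimerise.

Step 8
Reactants: 10 epoxy aldehyde
Product: 11 vinyl epoxide (C13=C14)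
Conditions: Ph3PCH3Br, KN(SiMe3)2, THF, −78 to 0 °C
Reagents that add atoms: methyltriphenylphosphonium bromide, C[P+](c1ccccc1)(c1ccccc1)c1ccccc1.[Br-]
Why: Wittig methylenation adds C14; the aldehyde is far more electrophilic toward the ylide than the epoxide.

Step 9
Reactants: 11 vinyl epoxide
Product: 13 C14 primary alcohol, via alkylborane 12 (not isolated)
Conditions: 9-BBN, THF, 0 °C to rt; H2O2, NaOH (aq), 0 °C
Reagents that add atoms: hydrogen peroxide, OO
Why: Hydroboration with 9-BBN is selective for the monosubstituted alkene over the trisubstituted one and places boron on C14. Cold alkaline peroxide then replaces boron by hydroxyl, completing the one-carbon homologation without touching the epoxide.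

Step 10
Reactants: 13 C14 primary alcohol
Product: 14 C14 iodide
Conditions: I2, PPh3, imidazole, CH2Cl2, 0 °C
Reagents that add atoms: iodine, II
Why: Appel-type iodination: iodide displaces the oxyphosphonium group at the primary carbon. The imidazole buffer should spare epoxide and silyl ether.

Step 11
Reactants: 14 C14 iodide
Product: 15 C3 primary alcohol
Conditions: DDQ, CH2Cl2/pH 7 buffer, 0 °C to rt
Reagents that add atoms: none
Why: Oxidative cleavage of the 4-methoxybenzyl ether by DDQ is neutral and leaves iodide, epoxide, alkene and the tertiary silyl ether alone.

Step 12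
Reactants: 15 C3 primary alcohol
Product: 16 C3 aldehyde
Conditions: Dess–Martin periodinane, NaHCO3, CH2Cl2, 0 °C to rt
Reagents that add atoms: none
Why: Buffered Dess–Martin oxidation; C4 is quaternary, so the α-silyloxy aldehyde is configurationally safe and cannot enolise.

Step 13
Reactants: 16 C3 aldehyde; 17 methyl 2-methylacetoacetate
Product: 18 δ-hydroxy-β-keto ester (3R,4S; C15 epimers and enol)
Conditions: 17, NaH then n-BuLi, THF, 0 °C; 16, −78 °C; AcOH quench at −78 °C
Reagents that add atoms: none
Why: Aldol addition of the γ-carbon of the β-keto ester dianion to a non-enolisable aldehyde forms C2–C3. With a bulky, non-chelating silyloxy group on C4, the polar Felkin–Anh transition state (C–O anti to the nucleophile, methyl beside the trajectory) should favour the 3R adduct; chelation would give 3S. Addition at −78 °C is much faster than alkylation of the dianion by the primary iodide.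

Step 14
Reactants: 18 δ-hydroxy-β-keto ester
Product: 20 C14 iodide and C1 enol triflate seco lactone, via β-keto lactone 19 (not isolated)
Conditions: K2CO3, MeOH, 0 °C to rt; evaporate; PhNTf2, THF, 0 °C to rt
Reagents that add atoms: N-phenyl-bis(trifluoromethanesulfonimide), O=S(=O)(N(c1ccccc1)S(=O)(=O)C(F)(F)F)C(F)(F)F
Why: Base-induced lactonisation (C3 hydroxyl onto the methyl ester, six-membered ring) gives the β-keto lactone as its potassium enolate 19, which PhNTf2 sulfonylates on oxygen. Triflation is placed last so that the vinylogous acyl triflate meets no nucleophile before the key step.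

Step 15
Reactants: 20 seco lactone
Product: 22 macrocyclic C1=C15 unsaturated lactone, via alkylzinc iodide 21 (not isolated)
Conditions: Zn dust (activated), LiCl, THF, 30 °C; then syringe-pump addition to Pd(PPh3)4 (10 mol%), THF, 55 °C, about 1 mM
Reagents that add atoms: none
Why: Zinc inserts into the primary C14–I bond, with LiCl keeping the alkylzinc iodide in solution; zinc metal at 30 °C should not reduce the enol triflate, the epoxide, the silyl ether or the alkene. Zerovalent palladium then adds oxidatively to the electron-poor C1–OTf bond, the alkylzinc transmetalates, and reductive elimination from the alkyl(alkenyl)palladium forms C14–C1. The closest known reaction type is the Negishi coupling of primary alkylzinc halides with enol triflates of β-keto esters and lactones, used here intramolecularly. The 14-membered carbocycle closes by reductive elimination from a 15-membered palladacycle, with the C1=C15 double bond left exocyclic to the new ring. No stereocentre is formed, and none is at risk, because C1 is sp2 and the bonds to C3, C4, C11 and C12 are not touched. Ring closure must win over intermolecular coupling; slow addition of preformed 21 to the catalyst keeps its stationary concentration very low. The epoxide must survive a carbon–zinc bond two carbons away; an alkylzinc iodide complexed by LiCl is a weak nucleophile and a mild Lewis acid, and insertion is run at 30 °C for this reason.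

Step 16
Reactants: 22 macrocyclic unsaturated lactone
Product: 24 (1R,15S) saturated lactone with C4 triethylsilyl ether, via C15-epimeric lactone 23 (not isolated)
Conditions: [(Ph3P)CuH]6, t-BuOH, PhMe, rt to 45 °C; then DBU, 60 °C
Reagents that add atoms: none
Why: Conjugate reduction by copper hydride: hydride should add to C1 on the face away from the C3–C4 bond and the macrocyclic bridge, which puts C14 cis to C4 (1R). Protonation of the enolate by t-BuOH is expected kinetically on the same outer face, giving the cis lactone 23. DBU then equilibrates C15 to the trans arrangement 24 with the methyl group anti to C14 (15S); any 24 formed directly is already the product. The isolated alkene and the epoxide are inert to the nucleophilic hydride.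

Step 17
Reactants: 24 saturated lactone silyl ether
Product: 25 C4 hydroxy lactone
Conditions: n-Bu4NF, AcOH, THF, 0 °C to rt
Reagents that add atoms: none
Why: Fluoride cleaves the tertiary triethylsilyl ether; acetic acid buffers the medium so that the C15 centre and the epoxide see neither strong base nor strong acid.

Step 18
Reactants: 25 C4 hydroxy lactone
Product: 26 target hydroperoxide CNP0319766.2
Conditions: O2, visible light, tetraphenylporphyrin (cat.), CH2Cl2, −20 °C
Reagents that add atoms: oxygen, O=O
Why: Schenck ene reaction of singlet oxygen with the only alkene: oxygen bonds to C7 while a hydrogen of the C8 methyl group is taken, shifting the double bond to C8=CH2. The methyl group lies on the more crowded side of the alkene (cis to C6) and can always align with the π-system. The 7S configuration depends on attack at the outer face of the ring in its preferred conformation.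

## Compound list

1 | geranyl bromide, (2E)-1-bromo-3,7-dimethylocta-2,6-diene | CC(C)=CCC/C(C)=C/CBr | starting material
2 | geranyl phenyl sulfone, {[(2E)-3,7-dimethylocta-2,6-dien-1-yl]sulfonyl}benzene | CC(C)=CCC/C(C)=C/CS(=O)(=O)c1ccccc1 | intermediate
3 | (R)-2-methylglycidol, [(2R)-2-methyloxiran-2-yl]methanol | C[C@@]1(CO)CO1 | starting material
4 | (2S)-2-[(4-methoxybenzyloxy)methyl]-2-methyloxirane (4-methoxybenzyl ether of 3, same spatial arrangement) | C[C@@]1(COCc2ccc(OC)cc2)CO1 | intermediate
5 | lithium (2S,5E)-1-(4-methoxybenzyloxy)-2,6,10-trimethyl-4-(phenylsulfonyl)undeca-5,9-dien-2-olate, both epimers at the sulfone carbon (not isolated) | CC(C)=CCC/C(C)=C/C(C[C@](C)(O[Li])COCc1ccc(OC)cc1)S(=O)(=O)c1ccccc1 | intermediate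
6 | triethyl{[(2S,5E)-1-(4-methoxybenzyloxy)-2,6,10-trimethyl-4-(phenylsulfonyl)undeca-5,9-dien-2-yl]oxy}silane, both epimers at the sulfone carbon | CC(C)=CCC/C(C)=C/C(C[C@](C)(O[Si](CC)(CC)CC)COCc1ccc(OC)cc1)S(=O)(=O)c1ccccc1 | intermediate
7 | (2E,6E,10S)-11-(4-methoxybenzyloxy)-2,6,10-trimethyl-8-(phenylsulfonyl)-10-(triethylsilyloxy)undeca-2,6-dien-1-ol, both epimers at the sulfone carbon | OC/C(C)=C/CC/C(C)=C/C(C[C@](C)(O[Si](CC)(CC)CC)COCc1ccc(OC)cc1)S(=O)(=O)c1ccccc1 | intermediate
8 | (2E,6E,10S)-11-(4-methoxybenzyloxy)-2,6,10-trimethyl-10-(triethylsilyloxy)undeca-2,6-dien-1-ol | OC/C(C)=C/CC/C(C)=C/CC[C@](C)(O[Si](CC)(CC)CC)COCc1ccc(OC)cc1 | intermediate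
9 | [(2S,3S)-3-[(3E,7S)-8-(4-methoxybenzyloxy)-3,7-dimethyl-7-(triethylsilyloxy)oct-3-en-1-yl]-2-methyloxiran-2-yl]methanol (C11–C12 epoxide, 11S,12S) | OC[C@]1(C)O[C@H]1CC/C(C)=C/CC[C@](C)(O[Si](CC)(CC)CC)COCc1ccc(OC)cc1 | intermediate
10 | (2R,3S)-3-[(3E,7S)-8-(4-methoxybenzyloxy)-3,7-dimethyl-7-(triethylsilyloxy)oct-3-en-1-yl]-2-methyloxirane-2-carbaldehyde (same spatial arrangement as 9; the label at the aldehyde-bearing carbon changes by ranking only) | O=C[C@]1(C)O[C@H]1CC/C(C)=C/CC[C@](C)(O[Si](CC)(CC)CC)COCc1ccc(OC)cc1 | intermediate
11 | (2S,3S)-2-ethenyl-3-[(3E,7S)-8-(4-methoxybenzyloxy)-3,7-dimethyl-7-(triethylsilyloxy)oct-3-en-1-yl]-2-methyloxirane | C=C[C@]1(C)O[C@H]1CC/C(C)=C/CC[C@](C)(O[Si](CC)(CC)CC)COCc1ccc(OC)cc1 | intermediate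
12 | 9-{2-[(2S,3S)-epoxide of 11]ethyl}-9-borabicyclo[3.3.1]nonane, boron on C14 (not isolated) | B1(CC[C@]2(C)O[C@H]2CC/C(C)=C/CC[C@](C)(O[Si](CC)(CC)CC)COCc2ccc(OC)cc2)C2CCCC1CCC2 | intermediate
13 | 2-[(2S,3S)-3-[(3E,7S)-8-(4-methoxybenzyloxy)-3,7-dimethyl-7-(triethylsilyloxy)oct-3-en-1-yl]-2-methyloxiran-2-yl]ethanol | OCC[C@]1(C)O[C@H]1CC/C(C)=C/CC[C@](C)(O[Si](CC)(CC)CC)COCc1ccc(OC)cc1 | intermediate
14 | (2S,3S)-2-(2-iodoethyl)-3-[(3E,7S)-8-(4-methoxybenzyloxy)-3,7-dimethyl-7-(triethylsilyloxy)oct-3-en-1-yl]-2-methyloxirane | ICC[C@]1(C)O[C@H]1CC/C(C)=C/CC[C@](C)(O[Si](CC)(CC)CC)COCc1ccc(OC)cc1 | intermediate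
15 | (2S,5E)-8-[(2S,3S)-3-(2-iodoethyl)-3-methyloxiran-2-yl]-2,6-dimethyl-2-(triethylsilyloxy)oct-5-en-1-ol | ICC[C@]1(C)O[C@H]1CC/C(C)=C/CC[C@](C)(O[Si](CC)(CC)CC)CO | intermediate
16 | (2S,5E)-8-[(2S,3S)-3-(2-iodoethyl)-3-methyloxiran-2-yl]-2,6-dimethyl-2-(triethylsilyloxy)oct-5-enal | ICC[C@]1(C)O[C@H]1CC/C(C)=C/CC[C@](C)(O[Si](CC)(CC)CC)C=O | intermediate
17 | methyl 2-methylacetoacetate (methyl 2-methyl-3-oxobutanoate, racemic) | COC(=O)C(C)C(C)=O | starting material
18 | methyl (5R,6S,9E)-5-hydroxy-12-[(2S,3S)-3-(2-iodoethyl)-3-methyloxiran-2-yl]-2,6,10-trimethyl-3-oxo-6-(triethylsilyloxy)dodec-9-enoate, both C2 epimers and enol | ICC[C@]1(C)O[C@H]1CC/C(C)=C/CC[C@](C)(O[Si](CC)(CC)CC)[C@H](O)CC(=O)C(C)C(=O)OC | intermediate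
19 | (6R)-4-hydroxy-6-[(2S,5E)-8-[(2S,3S)-3-(2-iodoethyl)-3-methyloxiran-2-yl]-6-methyl-2-(triethylsilyloxy)oct-5-en-2-yl]-3-methyl-5,6-dihydro-2H-pyran-2-one, formed as its potassium enolate (not isolated) | ICC[C@]1(C)O[C@H]1CC/C(C)=C/CC[C@](C)(O[Si](CC)(CC)CC)[C@H]1CC(O)=C(C)C(=O)O1 | intermediate
20 | (6R)-6-[(2S,5E)-8-[(2S,3S)-3-(2-iodoethyl)-3-methyloxiran-2-yl]-6-methyl-2-(triethylsilyloxy)oct-5-en-2-yl]-3-methyl-2-oxo-5,6-dihydro-2H-pyran-4-yl trifluoromethanesulfonate (C14 iodide, C1 enol triflate) | ICC[C@]1(C)O[C@H]1CC/C(C)=C/CC[C@](C)(O[Si](CC)(CC)CC)[C@H]1CC(OS(=O)(=O)C(F)(F)F)=C(C)C(=O)O1 | intermediate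
21 | C14 alkylzinc iodide of 20, as its LiCl complex (not isolated) | I[Zn]CC[C@]1(C)O[C@H]1CC/C(C)=C/CC[C@](C)(O[Si](CC)(CC)CC)[C@H]1CC(OS(=O)(=O)C(F)(F)F)=C(C)C(=O)O1 | intermediate
22 | (3R,4S,7E,11S,12S) macrocyclic C1=C15 unsaturated lactone: 14-membered carbocycle with 4,8,12-methyl groups, 7E alkene, 11,12-epoxide and C4 triethylsilyl ether, fused through C1–C3 to a 3-methyl-5,6-dihydropyran-2-one | C1/C=C(\C)CC[C@@H]2O[C@@]2(C)CCC2=C(C)C(=O)O[C@H](C2)[C@@](C)(O[Si](CC)(CC)CC)C1 | intermediate
23 | (1R,3R,4S,7E,11S,12S,15R) saturated lactone, C15 methyl cis to C14, C4 triethylsilyl ether (not isolated) | C1/C=C(\C)CC[C@@H]2O[C@@]2(C)CC[C@@H]2C[C@@H](OC(=O)[C@@H]2C)[C@@](C)(O[Si](CC)(CC)CC)C1 | intermediate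
24 | (1R,3R,4S,7E,11S,12S,15S) saturated lactone, C15 methyl trans to C14, C4 triethylsilyl ether | C1/C=C(\C)CC[C@@H]2O[C@@]2(C)CC[C@@H]2C[C@@H](OC(=O)[C@H]2C)[C@@](C)(O[Si](CC)(CC)CC)C1 | intermediate
25 | (1R,3R,4S,7E,11S,12S,15S) C4 hydroxy lactone | C1/C=C(\C)CC[C@@H]2O[C@@]2(C)CC[C@@H]2C[C@@H](OC(=O)[C@H]2C)[C@@](C)(O)C1 | intermediate
26 | CNP0319766.2, (1R,3R,4S,7S,11S,12S,15S) C7 hydroperoxide with C8 exocyclic methylene | C=C1CC[C@@H]2O[C@@]2(C)CC[C@@H]2C[C@@H](OC(=O)[C@H]2C)[C@@](C)(O)CC[C@@H]1OO | target

## Step count and least certain steps

Total step count: 18. Longest linear sequence: 17 steps (steps 1 and 3–18, from 1); step 2 is a one-step branch from 3.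

Step 15 (key step). The most likely failure is intermolecular coupling overtaking ring closure, because the chain has few conformational constraints. The second risk lies in the insertion stage: zinc halide Lewis acidity, or the C14–Zn bond itself, could open or rearrange the epoxide two carbons away. Protodemetalation or β-hydride elimination at palladium would cost material. Fallback: from 20, a nickel-catalysed reductive cross-electrophile coupling is used instead (NiBr2(MeOCH2CH2OMe), 4,4′-di-tert-butyl-2,2′-bipyridine, Mn powder, N,N-dimethylacetamide, slow addition at high dilution). Low-valent nickel adds to the enol triflate and captures the C14 radical formed from the iodide, so no organozinc accumulates beside the epoxide. The route is rejoined at 22, and the detour makes no compound outside the list (F0).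

Step 13. The likely failure is poor facial selectivity: the α-carbon is quaternary, so the Felkin–Anh preference rests only on methyl against a CH2 group. Two further risks are alkylation of the dianion by the iodide if the temperature rises, and migration of the silyl group from O4 to O3 during the basic lactonisation of step 14. Fallback: from 16, a catalyst-controlled vinylogous Mukaiyama aldol is run with the trimethylsilyl dienolate of 2,2,5,6-tetramethyl-4H-1,3-dioxin-4-one (Cu(OTf)2, Tol-BINAP of the handedness matched to the Felkin preference, (n-Bu4N)Ph3SiF2, THF, −78 °C). After desilylation this gives the δ-hydroxy dioxinone F1. Heating F1 in toluene expels acetone, and the acyl ketene is trapped by the C3 hydroxyl under neutral conditions to give 19 as the free enol. Triflation (PhNTf2, Et3N) then rejoins the route at 20.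

Step 16. The likely failure is slow hydride transfer to the fully substituted β-carbon C1, leading to incomplete conversion. A second risk is that the C15 equilibrium does not strongly favour the trans lactone. Fallback: from 22, nickel boride (NiCl2·6H2O, NaBH4, MeOH, 0 °C) adds both hydrogens from the outer face by surface hydrogenation and should give 23; DBU as in step 16 then gives 24. The detour makes no compound outside the list (F0).

Step 18. The likely failures are hydrogen abstraction from C6 (a tertiary C8 hydroperoxide with a shifted alkene) and poor facial selectivity at C7, which has no nearby control element. Fallback: from 24, the C7 configuration is set by reagent control. Photooxygenation as in step 18 is followed in the same flask by Ac2O, Et3N and 4-dimethylaminopyridine (Kornblum–DeLaMare dehydration of the secondary hydroperoxides of either configuration), giving the α-methylene ketone F2. Corey–Bakshi–Shibata reduction with the (S)-oxazaborolidine and BH3·SMe2 should give the (7R)-allylic alcohol F3, and MsCl with Et3N gives the mesylate F4. Displacement with concentrated H2O2 and K2CO3 in THF at 0 °C (SN2 with inversion, with the C4 oxygen still silylated so that it cannot close a tetrahydrofuran) gives the silyl-protected (7S)-hydroperoxide F5. Buffered fluoride as in step 17 then rejoins the route at 26.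

## Further compounds

F0 | step 15 | none | none
F1 | step 13 | 6-[(2R,3S,6E)-2-hydroxy-9-[(2S,3S)-3-(2-iodoethyl)-3-methyloxiran-2-yl]-3,7-dimethyl-3-(triethylsilyloxy)non-6-en-1-yl]-2,2,5-trimethyl-4H-1,3-dioxin-4-one | ICC[C@]1(C)O[C@H]1CC/C(C)=C/CC[C@](C)(O[Si](CC)(CC)CC)[C@H](O)CC1=C(C)C(=O)OC(C)(C)O1
F0 | step 16 | none | none
F2 | step 18 | C7 ketone with C8 exocyclic methylene, C4 triethylsilyl ether (1R,3R,4S,11S,12S,15S) | C=C1CC[C@@H]2O[C@@]2(C)CC[C@@H]2C[C@@H](OC(=O)[C@H]2C)[C@@](C)(O[Si](CC)(CC)CC)CCC1=O
F3 | step 18 | (7R)-allylic alcohol, C4 triethylsilyl ether | C=C1CC[C@@H]2O[C@@]2(C)CC[C@@H]2C[C@@H](OC(=O)[C@H]2C)[C@@](C)(O[Si](CC)(CC)CC)CC[C@H]1O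
F4 | step 18 | (7R)-methanesulfonate, C4 triethylsilyl ether | C=C1CC[C@@H]2O[C@@]2(C)CC[C@@H]2C[C@@H](OC(=O)[C@H]2C)[C@@](C)(O[Si](CC)(CC)CC)CC[C@H]1OS(C)(=O)=O
F5 | step 18 | (7S)-hydroperoxide, C4 triethylsilyl ether of 26 | C=C1CC[C@@H]2O[C@@]2(C)CC[C@@H]2C[C@@H](OC(=O)[C@H]2C)[C@@](C)(O[Si](CC)(CC)CC)CC[C@@H]1OO
A1 | alternative 1 | (2E,6E,10E)-2,6,10-trimethyldodeca-2,6,10-triene-1,12-diol (12-hydroxyfarnesol) | OC/C(C)=C/CC/C(C)=C/CC/C(C)=C/CO
A2 | alternative 1 | (2S,3S,10S,11S)-2,3:10,11-bis-epoxy diol | OC[C@@H]1O[C@@]1(C)CC/C=C(\C)CC[C@@H]1O[C@@]1(C)CO
A3 | alternative 2 | macrocyclic C3,C4-diol with a 1-(trifluoromethylsulfonyloxy)ethenyl group on C1 (C15 alkenyl triflate) | C1/C=C(\C)CC[C@@H]2O[C@@]2(C)CC[C@@H](C(=C)OS(=O)(=O)C(F)(F)F)C[C@@H](O)[C@@](C)(O)C1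
A4 | alternative 2 | macrocyclic α-methylene δ-lactone | C1/C=C(\C)CC[C@@H]2O[C@@]2(C)CC[C@@H]2C[C@@H](OC(=O)C2=C)[C@@](C)(O)C1
A5 | alternative 3 | 16-membered allyl β-keto ester (C8 ketone, ester oxygen on C10, C7 tert-butyldimethylsilyl ether) | O=C1CC(=O)OC/C=C(\C)CC[C@@H]2C[C@@H](OC(=O)[C@H]2C)[C@@](C)(O)CC[C@H]1O[Si](C)(C)C(C)(C)C
A6 | alternative 3 | 14-membered C8 ketone with E C11=C12 alkene | O=C1CC/C=C(\C)CC[C@@H]2C[C@@H](OC(=O)[C@H]2C)[C@@](C)(O)CC[C@H]1O[Si](C)(C)C(C)(C)C
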